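## Retrosynthetic overview
1. Ring B is closed last. The target comes from an acid-triggered Friedel–Crafts closure (C1–C8a) of an open-chain benzylic-alcohol pentaol, which comes from global LiAlH4 reduction of a trans-disubstituted γ-butyrolactone.
2. That lactone comes from an aldol union (future C1–C2 bond) of (R)-β-(syringylmethyl)-γ-butyrolactone with acyl-protected vanillin.
3. Key disconnection: the ring C–O bond of the lactone. It is made by enantiotopos-selective Baeyer–Villiger oxygen insertion into a prochiral 3-(arylmethyl)cyclobutanone. This sets the only catalyst-controlled stereocentre (C3), which then relays C2 and C1.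
4. The cyclobutanone comes from dichloroketene [2+2] cycloaddition and dechlorination on O-pivaloyl methoxyeugenol.
5. Ring order: cyclobutanone, then γ-lactone (ring expansion), then reductive opening, then ring B of the tetralin.

Assumption: the sense of induction of the new catalyst in step 3 cannot be predicted with certainty. The IDPi enantiomer that delivers (R)-6 is used, and the assignment is checked against (R)-6 made by the known fallback sequence.

## Route

Step 1
Reactants: 1 4-allyl-2,6-dimethoxyphenol (methoxyeugenol)
Product: 2 4-allyl-2,6-dimethoxyphenyl pivalate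
Conditions: PivCl (1.2 equiv), Et3N (1.5 equiv), DMAP (5 mol %), CH2Cl2, 0 °C to rt
Reagents that add atoms: pivaloyl chloride, CC(C)(C)C(=O)Cl
Why: DMAP-catalysed O-acylation of the hindered phenol gives an ester without α-hydrogens that tolerates ketene, Zn/AcOH, silylium and amide-base conditions and is removed at no extra cost by LiAlH4 in step 5.

Step 2
Reactants: 2 4-allyl-2,6-dimethoxyphenyl pivalate
Product: 4 3-[3,5-dimethoxy-4-(pivaloyloxy)benzyl]cyclobutanone, via 2,2-dichlorocyclobutanone 3 (not isolated)
Conditions: Cl3CCOCl (2 equiv), Zn dust (4 equiv), Et2O, ultrasound, 15–20 °C, 2 h; then AcOH, Zn dust (6 equiv), Et2O distilled off, 60 °C, 3 h, same flask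
Reagents that add atoms: trichloroacetyl chloride, ClC(Cl)(Cl)C(=O)Cl
Why: The ketene–alkene [2+2] cycloaddition joins the ketene carbonyl carbon to the terminal alkene carbon (3-substituted ring only), and Zn/AcOH reductive dechlorination then gives the achiral, mirror-symmetric cyclobutanone, as is well established for allylarenes.

Step 3
Reactants: 4 3-[3,5-dimethoxy-4-(pivaloyloxy)benzyl]cyclobutanone
Product: 6 (R)-4-[3,5-dimethoxy-4-(pivaloyloxy)benzyl]dihydrofuran-2(3H)-one, via bis-silyl Criegee perketal 5 (not isolated)
Conditions: (Me3SiO)2 (1.3 equiv), IDPi acid (confined imidodiphosphorimidate from two 3,3'-diaryl-BINOL units, N-triflyl core, 3 mol %) of the enantiomeric series that delivers (R)-6, toluene, −60 °C, 36 h; 6 recrystallised to raise ee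
Reagents that add atoms: bis(trimethylsilyl) peroxide, C[Si](C)(C)OO[Si](C)(C)C
Why: Proposed new method: an enantiotopos-selective Baeyer–Villiger oxidation run as silylium counteranion-directed catalysis, in which the IDPi acid is silylated by (Me3SiO)2 to Me3Si–IDPi, this silylates the strained ketone so that (Me3SiO)2 adds to give the mirror-symmetric perketal 5, and renewed silylation of the terminal peroxy oxygen turns it into the leaving group (Me3Si)2O; inside the tight ion pair with the confined chiral anion only the O–O rotamer that keeps the arylmethyl arm outside the pocket fits, so just one of the two enantiotopic ring CH2 groups lies antiperiplanar to O–O and migrates to oxygen, forming the lactone C–O bond and fixing the future C3 as R; the peroxide is inert to the ketone without silylium activation, which removes the racemic background that limits aqueous H2O2 protocols, and ring-strain release keeps the barrier low at −60 °C; the closest known reaction types are the achiral Me3SiOTf-catalysed Baeyer–Villiger oxidation with bis(trimethylsilyl) peroxide, the chiral phosphoric acid/H2O2 desymmetrisation of 3-substituted cyclobutanones, and IDPi silylium catalysis of carbonyl additions.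

Step 4
Reactants: 6 (R)-4-[3,5-dimethoxy-4-(pivaloyloxy)benzyl]dihydrofuran-2(3H)-one; 7 4-formyl-2-methoxyphenyl isobutyrate (vanillin isobutyrate)
Product: 9 (3S,4R)-4-[3,5-dimethoxy-4-(pivaloyloxy)benzyl]-3-{hydroxy[4-(isobutyryloxy)-3-methoxyphenyl]methyl}dihydrofuran-2(3H)-one (both carbinol epimers), via lithium enolate 8 (not isolated)
Conditions: LiN(SiMe3)2 (1.0 equiv), THF, −78 °C, 30 min; 7 (1.1 equiv), −78 °C, 20 min; AcOH quench at −78 °C
Reagents that add atoms: none
Why: In this lithium-enolate aldol addition the aldehyde approaches anti to the β-arylmethyl group, which sets the future C2 trans to C3, while the carbinol epimers do not matter because that centre is ionised in step 5 and any acyl scrambling is erased by LiAlH4.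

Step 5
Reactants: 9 (3S,4R)-aldol adduct
Product: 11 (+)-8-methoxyisolariciresinol, via benzylic-alcohol pentaol 10 (not isolated)
Conditions: LiAlH4 (5 equiv), THF, 0 °C to rt, 2 h; then 2 M aq HCl to pH 1, THF–H2O (about 0.02 M), 45 °C, 4–6 h, N2
Reagents that add atoms: none
Why: Global LiAlH4 reduction (lactone to 1,4-diol, both aryl esters to phenols) is followed by acid ionisation of the p-hydroxybenzylic alcohol to a quinone-methide-type cation and a six-membered intramolecular Friedel–Crafts alkylation at the ring position ortho and para to the two methoxy groups, through a chair-like arrangement that places the guaiacyl group pseudo-equatorial and trans to C2 (C1 = S), with reversible capture by oxygen funnelling all material to the C–C product.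

## Compound list
1 | 4-allyl-2,6-dimethoxyphenol (methoxyeugenol) | C=CCc1cc(OC)c(O)c(OC)c1 | starting material
2 | 4-allyl-2,6-dimethoxyphenyl pivalate | C=CCc1cc(OC)c(OC(=O)C(C)(C)C)c(OC)c1 | intermediate
3 | (±)-2,2-dichloro-3-[3,5-dimethoxy-4-(pivaloyloxy)benzyl]cyclobutanone | O=C1CC(Cc2cc(OC)c(OC(=O)C(C)(C)C)c(OC)c2)C1(Cl)Cl | intermediate
4 | 3-[3,5-dimethoxy-4-(pivaloyloxy)benzyl]cyclobutanone (achiral, prochiral) | O=C1CC(Cc2cc(OC)c(OC(=O)C(C)(C)C)c(OC)c2)C1 | intermediate
5 | 1-(trimethylsilyloxy)-1-(trimethylsilylperoxy)-3-[3,5-dimethoxy-4-(pivaloyloxy)benzyl]cyclobutane (achiral, cis/trans) | C[Si](C)(C)OOC1(O[Si](C)(C)C)CC(Cc2cc(OC)c(OC(=O)C(C)(C)C)c(OC)c2)C1 | intermediate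
6 | (R)-4-[3,5-dimethoxy-4-(pivaloyloxy)benzyl]dihydrofuran-2(3H)-one | O=C1C[C@@H](Cc2cc(OC)c(OC(=O)C(C)(C)C)c(OC)c2)CO1 | intermediate
7 | 4-formyl-2-methoxyphenyl isobutyrate (vanillin isobutyrate) | CC(C)C(=O)Oc1ccc(C=O)cc1OC | starting material
8 | lithium enolate of 6 (R at the ring CH) | [Li+].[O-]C1=C[C@@H](Cc2cc(OC)c(OC(=O)C(C)(C)C)c(OC)c2)CO1 | intermediate
9 | (3S,4R)-4-[3,5-dimethoxy-4-(pivaloyloxy)benzyl]-3-{hydroxy[4-(isobutyryloxy)-3-methoxyphenyl]methyl}dihydrofuran-2(3H)-one, carbinol epimers | COc1cc(C[C@H]2COC(=O)[C@@H]2C(O)c3ccc(OC(=O)C(C)C)c(OC)c3)cc(OC)c1OC(=O)C(C)(C)C | intermediate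
10 | (2R,3R)-2-[hydroxy(4-hydroxy-3-methoxyphenyl)methyl]-3-(4-hydroxy-3,5-dimethoxybenzyl)butane-1,4-diol, carbinol epimers | COc1cc(C[C@@H](CO)[C@H](CO)C(O)c2ccc(O)c(OC)c2)cc(OC)c1O | intermediate
11 | (+)-8-methoxyisolariciresinol, (1S,2R,3R), all-trans | COc1cc([C@H]2c3c(cc(OC)c(O)c3OC)C[C@@H](CO)[C@@H]2CO)ccc1O | target

## Step count and risks
Total steps: 5. Longest linear sequence: 5 (1 → 2 → 4 → 6 → 9 → 11).

**Step 3 (the new reaction).** The risks are three:
- modest ee, because the stereocentre sits two bonds from the reacting carbonyl;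
- Lewis-acid decomposition of the peroxide;
- product inhibition by the lactone.

The fallback uses known chemistry, sets out from 4 and returns at 6. It desymmetrises by C–H selection instead of C–C selection. Enantioselective deprotonation with lithium bis[(S)-1-phenylethyl]amide and Me3SiCl as internal quench (THF, −100 °C) gives (R)-3-[3,5-dimethoxy-4-(pivaloyloxy)benzyl]-1-(trimethylsilyloxy)cyclobut-1-ene F1. Ozonolysis (CH2Cl2–MeOH, −78 °C) with NaBH4 work-up gives (R)-4-[3,5-dimethoxy-4-(pivaloyloxy)phenyl]-3-(hydroxymethyl)butanoic acid F2. F2 closes to 6 on acidification. The antipodal amide is taken if the sense proves opposite.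

**Step 4.** The risk is that the enolate or the lithium aldolate attacks the activated aryl ester of 7, or that the base touches the pivalate of 6. The fallback sets out from 6 and returns at 9. It leaves the basic aldolate manifold for a Lewis-acid Mukaiyama aldol. Adding LiN(SiMe3)2 to a −78 °C mixture of 6 and Me3SiCl gives the ketene silyl acetal (R)-4-[3,5-dimethoxy-4-(pivaloyloxy)benzyl]-2-(trimethylsilyloxy)-4,5-dihydrofuran F3. F3 adds to 7 with BF3·OEt2 (CH2Cl2, −78 °C), again anti to the β-substituent, and gives 9 after aqueous work-up.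

**Step 5.** The risks are a stall at an O-captured ether, oligomerisation of the quinone methide, or hydride loss of the benzylic oxygen during the reduction. The fallback sets out from 9 and returns at 11. It closes ring B before the reduction. Dehydrative Friedel–Crafts cyclisation of 9 with TfOH (10 mol %) in (CF3)2CHOH at rt gives the all-trans aryltetralin lactone bis-ester F4 (1S,2R,3R in tetralin numbering; C=O on C2, OCH2 on C3). LiAlH4 (THF, 0 °C to rt) then reduces the lactone and cleaves both aryl esters to give 11, as in the known conidendrin-to-isolariciresinol reduction.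

## Further compounds
F1 | step 3 | (R)-3-[3,5-dimethoxy-4-(pivaloyloxy)benzyl]-1-(trimethylsilyloxy)cyclobut-1-ene | C[Si](C)(C)OC1=C[C@H](Cc2cc(OC)c(OC(=O)C(C)(C)C)c(OC)c2)C1
F2 | step 3 | (R)-4-[3,5-dimethoxy-4-(pivaloyloxy)phenyl]-3-(hydroxymethyl)butanoic acid | OC[C@H](Cc1cc(OC)c(OC(=O)C(C)(C)C)c(OC)c1)CC(=O)O
F3 | step 4 | (R)-4-[3,5-dimethoxy-4-(pivaloyloxy)benzyl]-2-(trimethylsilyloxy)-4,5-dihydrofuran | C[Si](C)(C)OC1=C[C@@H](Cc2cc(OC)c(OC(=O)C(C)(C)C)c(OC)c2)CO1
F4 | step 5 | all-trans (1S,2R,3R) aryltetralin lactone bis-ester (7-pivalate, 4'-isobutyrate) | COc1cc([C@H]2c3c(cc(OC)c(OC(=O)C(C)(C)C)c3OC)C[C@H]4COC(=O)[C@H]24)ccc1OC(=O)C(C)C
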